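**Retrosynthetic overview**

1. C7=C8 and C7'=C8' are cut (two Wittig reactions on the C20 dial C8–C8'), which leaves two C15 end groups.
2. C2 (ring) and C2' (chain) have the same spatial sense, and each sits in a lavandulyl unit (C1 with C16/C17, C2 with its C5 branch, C3). Both end groups, 30 of the 50 carbons and both stereocentres therefore come from two molecules of (R)-lavandulol; no stereocentre is made.
3. Ring end: C3–C4 by acetoacetate dianion alkylation. The isopropenyl carbon C1 is first tied to the C5 oxygen (temporary C1–O bond, an oxane ring that is not in the target). The key Lewis acid [1,3] O→C shift then trades C1–O for C1–C6, closing the carbocycle with quaternary C1 next to C2; the C5 ketone and C6 ester then fix C5=C6 (triflate, methyl).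
4. Chain end: C3'=C4' by Julia–Kocienski olefination; the same Markovnikov hydration of the isopropenyl group gives C1'–OH, which is kept here.
5. Ring order: temporary oxane (step 4), then the cyclohexane (step 5), then the cyclohexene (steps 6–7); the polyene is joined last.

Key step: step 5

Assumption: (R)-(−)-lavandulol (the natural enantiomer), crocetin dialdehyde and (2E)-4-acetoxy-2-methylbut-2-enal are taken as commercial; atom labels follow carotenoid numbering (C1–C18 ring end, primed numbers chain end), and all polyene steps are run under argon in dim light.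

**Route**

Step 1
Reactants: 1 (R)-lavandulol
Product: 2 (R)-lavandulyl iodide [(3R)-3-(iodomethyl)-2,6-dimethylhepta-1,5-diene]
Conditions: I2, PPh3, imidazole, CH2Cl2, 0 °C → rt
Reagents that add atoms: iodine, II
Why: Appel-type iodination converts the primary alcohol by SN2 at C3 under neutral conditions, so the adjacent allylic stereocentre C2 and both alkenes are untouched.

Step 2
Reactants: 2 (R)-lavandulyl iodide; 3 ethyl acetoacetate
Product: 4 ethyl (6R)-9-methyl-3-oxo-6-(prop-1-en-2-yl)dec-8-enoate
Conditions: 3, NaH then n-BuLi, THF, 0 °C; 2, DMPU, 0 °C → rt; aq. HCl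
Reagents that add atoms: none
Why: Acetoacetate dianion γ-alkylation displaces the primary iodide (SN2) to form C3–C4 and brings in C4–C7 with the C5 ketone and C7 ester in place; no stereocentre is formed and H-2 is not acidic.

Step 3
Reactants: 4 olefinic β-keto ester; 5 methyl methacrylate
Product: 6 10-ethyl 1-methyl (2E,5R)-2-methyl-8-oxo-5-(prop-1-en-2-yl)dec-2-enedioate
Conditions: Hoveyda–Grubbs II (5 mol%), 5 (10 equiv), 1,4-benzoquinone (10 mol%), CH2Cl2, 45 °C
Reagents that add atoms: none
Why: Ru-catalysed olefin cross-metathesis of the trisubstituted prenyl alkene with a methacrylate (isobutene is lost) should give the thermodynamically favoured E-enoate, i.e. the oxidised C5 branch, while the α-branched isopropenyl group is inert to the catalyst; it also removes the only other electron-rich alkene before the ring closure.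

Step 4
Reactants: 6 enoate β-keto ester
Product: 9 ethyl (2E)-2-[(5R)-5-[(2E)-4-methoxy-3-methyl-4-oxobut-2-en-1-yl]-6,6-dimethyloxan-2-ylidene]acetate, via organomercurial 7 (not isolated), via cyclic hemiketal 8 (not isolated)
Conditions: Hg(OAc)2 (1.05 equiv), THF/H2O, 0 °C; NaBH4, aq. NaOH, 0 °C; crude, PPTS (cat.), PhMe, 4 Å MS, 60 °C
Reagents that add atoms: water, O
Why: Markovnikov oxymercuration–demercuration attacks the 1,1-disubstituted alkene (the fastest alkene class; the enoate is inert) through a bridged mercurinium ion, so C1 gains oxygen without a free cation next to C2, the tertiary alcohol closes onto the C5 ketone and acid-catalysed dehydration of the hemiketal gives the conjugated exocyclic enol ether; the anomeric centre is destroyed again and no stereocentre is created.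

Step 5
Reactants: 9 oxan-2-ylidene acetate
Product: 10 ethyl (3R)-3-[(2E)-4-methoxy-3-methyl-4-oxobut-2-en-1-yl]-2,2-dimethyl-6-oxocyclohexane-1-carboxylate (C-1 epimers and enol)
Conditions: SnCl4 (1.5 equiv), 2,6-di-tert-butyl-4-methylpyridine (0.3 equiv), CH2Cl2, −78 → −20 °C
Reagents that add atoms: none
Why: SnCl4 binds the vinylogous carbonate carbonyl and the tertiary C1–O bond ionises to an intimate pair of a C1 carbocation and the tin enolate of the β-keto ester, which recombines at carbon: a Lewis acid-mediated [1,3] O→C rearrangement (ionisation–recombination as in Ferrier and Petasis–Ferrier carbocyclisations, and the enol ether-to-carbocycle funnel of SnCl4 cyclisations of olefinic β-keto esters). The ring closes by C-alkylation of the enolate carbon C6 at the trigonal cation C1, a 6-(enolendo) closure through a chair with the C2 branch equatorial, forming C1–C6 and the quaternary C1. C2 is not a reacting centre and keeps the lavandulol configuration; the new C6 centre is epimerisable and disappears in step 6, so no stereocontrol is needed there. Selectivity for C- over O-recombination is thermodynamic, since return at oxygen only regenerates 9 whereas the C–C bond does not reionise. Integrity at C2 needs ion-pair collapse to outrun loss of H-2 from the cation, which the low temperature, the non-basic medium and the proximity of the enolate should secure, and the hindered pyridine removes protons so that any alkene formed by elimination cannot be reprotonated (which would racemise C2) or add to the chelated ketone. The side-chain enoate is not nucleophilic and no other alkene is left, which is why the prenyl group was converted in step 3.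

Step 6
Reactants: 10 cyclic β-keto ester
Product: 11 ethyl (5R)-5-[(2E)-4-methoxy-3-methyl-4-oxobut-2-en-1-yl]-6,6-dimethyl-2-[(trifluoromethanesulfonyl)oxy]cyclohex-1-ene-1-carboxylate
Conditions: NaH, Et2O, 0 °C; Tf2O, −78 → 0 °C
Reagents that add atoms: trifluoromethanesulfonic anhydride, O=S(=O)(OS(=O)(=O)C(F)(F)F)C(F)(F)F
Why: O-sulfonylation of the sodium enolate of the β-keto ester; only the doubly activated C6 can enolise, so the vinyl triflate fixes the double bond at C5=C6 and removes the C6 stereocentre.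

Step 7
Reactants: 11 enol triflate
Product: 12 ethyl (5R)-5-[(2E)-4-methoxy-3-methyl-4-oxobut-2-en-1-yl]-2,6,6-trimethylcyclohex-1-ene-1-carboxylate
Conditions: MeZnCl, Pd(PPh3)4 (5 mol%), THF, 50 °C
Reagents that add atoms: methylzinc chloride, C[Zn]Cl
Why: Negishi cross-coupling of the electron-poor enol triflate installs the C5 methyl (C18) with the alkene position retained, and the organozinc touches neither ester.

Step 8
Reactants: 12 diester
Product: 13 (2E)-4-[(1R)-3-(hydroxymethyl)-2,2,4-trimethylcyclohex-3-en-1-yl]-2-methylbut-2-en-1-ol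
Conditions: DIBAL-H (5 equiv), CH2Cl2, −78 → 0 °C; Rochelle salt
Reagents that add atoms: none
Why: DIBAL-H 1,2-reduction of both conjugated esters gives the allylic alcohols at C7 and at the branch terminus without conjugate reduction.

Step 9
Reactants: 13 diol
Product: 14 (2E)-4-[(1R)-3-(hydroxymethyl)-2,2,4-trimethylcyclohex-3-en-1-yl]-2-methylbut-2-en-1-yl acetate
Conditions: immobilised Candida antarctica lipase B, vinyl acetate, MTBE, rt
Reagents that add atoms: vinyl acetate, CC(=O)OC=C
Why: Lipase-catalysed transesterification with an irreversible acyl donor should acylate only the unhindered branch alcohol, since the C7 carbinol between the tetrasubstituted alkene and the gem-dimethyl carbon is too hindered for the enzyme.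

Step 10
Reactants: 14 monoacetate
Product: 15 {[(5R)-5-[(2E)-4-(acetyloxy)-3-methylbut-2-en-1-yl]-2,6,6-trimethylcyclohex-1-en-1-yl]methyl}triphenylphosphonium bromide
Conditions: PPh3·HBr, CH2Cl2, rt
Reagents that add atoms: triphenylphosphine hydrobromide, [Br-].[PH+](c1ccccc1)(c1ccccc1)c1ccccc1
Why: Allylic phosphonium salt formation via the tertiary-allylic cyclogeranyl cation, which PPh3 captures at the primary terminus C7; the acetate keeps the branch alcohol from ionising in the same way.

Step 11
Reactants: 15 ring-end phosphonium salt; 16 crocetin dialdehyde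
Product: 18 (2R)-2-[(2E)-4-hydroxy-3-methylbut-2-en-1-yl]-8'-apo-β-caroten-8'-al, via acetoxy apocarotenal 17 (not isolated)
Conditions: 16 (3 equiv), NaOMe, MeOH/CH2Cl2, 0 °C → rt; then further NaOMe/MeOH, rt
Reagents that add atoms: none
Why: Wittig olefination of the semi-stabilised cyclogeranylidene ylide with one formyl group of the excess dial forms C7=C8 (the strained 7Z isomer should revert to E on warming), and methoxide then transesterifies the acetate (Zemplén) to free the branch alcohol.

Step 12
Reactants: 1 (R)-lavandulol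
Product: 19 5-{[(2R)-5-methyl-2-(prop-1-en-2-yl)hex-4-en-1-yl]sulfanyl}-1-phenyl-1H-tetrazole
Conditions: 1-phenyl-1H-tetrazole-5-thiol, PPh3, DIAD, THF, 0 °C → rt
Reagents that add atoms: 1-phenyl-1H-tetrazole-5-thiol, Sc1nnnn1-c1ccccc1
Why: Mitsunobu thioetherification of the primary alcohol (SN2 at C3') with the acidic tetrazole thiol; the stereocentre C2' is β to the reacting carbon and untouched.

Step 13
Reactants: 19 PT sulfide
Product: 20 5-{[(2R)-5-methyl-2-(prop-1-en-2-yl)hex-4-en-1-yl]sulfonyl}-1-phenyl-1H-tetrazole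
Conditions: (NH4)6Mo7O24·4H2O (10 mol%), 30% H2O2, EtOH, 0 °C → rt
Reagents that add atoms: hydrogen peroxide, OO
Why: Molybdate-catalysed peroxide oxidation of sulfide to sulfone, in which the peroxomolybdate oxidises sulfur far faster than it epoxidises unactivated alkenes.

Step 14
Reactants: 20 PT sulfone; 21 (2E)-4-acetoxy-2-methylbut-2-enal
Product: 22 (2E,4E,6S)-3,9-dimethyl-6-(prop-1-en-2-yl)deca-2,4,8-trien-1-yl acetate
Conditions: KHMDS (0.98 equiv), DME, −60 °C; 21, −60 °C → rt; aq. NH4Cl
Reagents that add atoms: none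
Why: Julia–Kocienski olefination, in which the PT-sulfonyl carbanion adds to the enal and Smiles rearrangement with anti-elimination of SO2 and tetrazolate gives the E-alkene C3'=C4' conjugated to C5'=C6'; with no excess base H-2' is not removed and C2' stays intact.

Step 15
Reactants: 22 triene acetate
Product: 25 (2E,4E,6S)-6-(2-hydroxypropan-2-yl)-3,9-dimethyldeca-2,4,8-trien-1-ol, via organomercurial 23 (not isolated), via hydroxy acetate 24 (not isolated)
Conditions: Hg(OAc)2 (1.0 equiv), THF/H2O, 0 °C; NaBH4, aq. NaOH, 0 °C → rt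
Reagents that add atoms: water, O
Why: Markovnikov oxymercuration–demercuration is selective for the 1,1-disubstituted alkene over the trisubstituted prenyl alkene and the diene (as in the monohydration of limonene) and gives the tertiary alcohol at C1' (two methyls, no new stereocentre), and the alkaline demercuration medium saponifies the allylic acetate.

Step 16
Reactants: 25 diol
Product: 26 [(2E,4E,6S)-6-(2-hydroxypropan-2-yl)-3,9-dimethyldeca-2,4,8-trien-1-yl]triphenylphosphonium bromide
Conditions: PPh3·HBr, MeOH/CH2Cl2, 0 °C → rt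
Reagents that add atoms: triphenylphosphine hydrobromide, [Br-].[PH+](c1ccccc1)(c1ccccc1)c1ccccc1
Why: Allylic phosphonium salt formation via the pentadienyl cation C3'–C7', which PPh3 captures at the unhindered primary terminus C7'; the tertiary alcohol does not ionise under this weak acid.

Step 17
Reactants: 18 C35 hydroxy aldehyde; 26 chain-end phosphonium salt
Product: 27 (2R,2'S)-2-[(2E)-4-hydroxy-3-methylbut-2-en-1-yl]-2'-(3-methylbut-2-en-1-yl)-3',4'-didehydro-1',2'-dihydro-β,ψ-caroten-1'-ol (CNP0286110.1)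
Conditions: NaOMe, MeOH/CH2Cl2, rt; then n-heptane, reflux (Z→E), crystallisation
Reagents that add atoms: none
Why: Wittig olefination of the pentadienyl ylide with the C35 aldehyde forms C7'=C8' and completes the C50 polyene, and heating should equilibrate Z isomers of the new disubstituted bond to the all-E compound; both stereocentres are remote from the reacting carbons.

**Compound list**

1 | (R)-lavandulol [(2R)-5-methyl-2-(prop-1-en-2-yl)hex-4-en-1-ol] | CC(C)=CC[C@@H](CO)C(C)=C | starting material
2 | (R)-lavandulyl iodide [(3R)-3-(iodomethyl)-2,6-dimethylhepta-1,5-diene] | CC(C)=CC[C@@H](CI)C(C)=C | intermediate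
3 | ethyl acetoacetate | CCOC(=O)CC(C)=O | starting material
4 | ethyl (6R)-9-methyl-3-oxo-6-(prop-1-en-2-yl)dec-8-enoate | CC(C)=CC[C@@H](CCC(=O)CC(=O)OCC)C(C)=C | intermediate
5 | methyl methacrylate | COC(=O)C(C)=C | starting material
6 | 10-ethyl 1-methyl (2E,5R)-2-methyl-8-oxo-5-(prop-1-en-2-yl)dec-2-enedioate | COC(=O)/C(C)=C/C[C@@H](CCC(=O)CC(=O)OCC)C(C)=C | intermediate
7 | 10-ethyl 1-methyl (2E,5R)-5-[1-(acetoxymercurio)-2-hydroxypropan-2-yl]-2-methyl-8-oxodec-2-enedioate (both carbinol epimers) | COC(=O)/C(C)=C/C[C@@H](CCC(=O)CC(=O)OCC)C(C)(O)C[Hg]OC(C)=O | intermediate (not isolated)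
8 | ethyl 2-[(5R)-2-hydroxy-5-[(2E)-4-methoxy-3-methyl-4-oxobut-2-en-1-yl]-6,6-dimethyloxan-2-yl]acetate (both anomers) | CCOC(=O)CC1(O)CC[C@H](C/C=C(\C)C(=O)OC)C(C)(C)O1 | intermediate (not isolated)
9 | ethyl (2E)-2-[(5R)-5-[(2E)-4-methoxy-3-methyl-4-oxobut-2-en-1-yl]-6,6-dimethyloxan-2-ylidene]acetate | CCOC(=O)/C=C1\CC[C@H](C/C=C(\C)C(=O)OC)C(C)(C)O1 | intermediate
10 | ethyl (3R)-3-[(2E)-4-methoxy-3-methyl-4-oxobut-2-en-1-yl]-2,2-dimethyl-6-oxocyclohexane-1-carboxylate | CCOC(=O)C1C(=O)CC[C@H](C/C=C(\C)C(=O)OC)C1(C)C | intermediate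
11 | ethyl (5R)-5-[(2E)-4-methoxy-3-methyl-4-oxobut-2-en-1-yl]-6,6-dimethyl-2-[(trifluoromethanesulfonyl)oxy]cyclohex-1-ene-1-carboxylate | CCOC(=O)C1=C(OS(=O)(=O)C(F)(F)F)CC[C@H](C/C=C(\C)C(=O)OC)C1(C)C | intermediate
12 | ethyl (5R)-5-[(2E)-4-methoxy-3-methyl-4-oxobut-2-en-1-yl]-2,6,6-trimethylcyclohex-1-ene-1-carboxylate | CCOC(=O)C1=C(C)CC[C@H](C/C=C(\C)C(=O)OC)C1(C)C | intermediate
13 | (2E)-4-[(1R)-3-(hydroxymethyl)-2,2,4-trimethylcyclohex-3-en-1-yl]-2-methylbut-2-en-1-ol | OCC1=C(C)CC[C@H](C/C=C(\C)CO)C1(C)C | intermediate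
14 | (2E)-4-[(1R)-3-(hydroxymethyl)-2,2,4-trimethylcyclohex-3-en-1-yl]-2-methylbut-2-en-1-yl acetate | OCC1=C(C)CC[C@H](C/C=C(\C)COC(C)=O)C1(C)C | intermediate
15 | {[(5R)-5-[(2E)-4-(acetyloxy)-3-methylbut-2-en-1-yl]-2,6,6-trimethylcyclohex-1-en-1-yl]methyl}triphenylphosphonium bromide | C(C1=C(C)CC[C@H](C/C=C(\C)COC(C)=O)C1(C)C)[P+](c1ccccc1)(c1ccccc1)c1ccccc1.[Br-] | intermediate
16 | crocetin dialdehyde [(2E,4E,6E,8E,10E,12E,14E)-2,6,11,15-tetramethylhexadeca-2,4,6,8,10,12,14-heptaenedial] | O=C/C(C)=C/C=C/C(C)=C/C=C/C=C(C)/C=C/C=C(C)/C=O | starting material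
17 | (2R)-2-[(2E)-4-acetoxy-3-methylbut-2-en-1-yl]-8'-apo-β-caroten-8'-al | O=C/C(C)=C/C=C/C(C)=C/C=C/C=C(C)/C=C/C=C(C)/C=C/C1=C(C)CC[C@H](C/C=C(\C)COC(C)=O)C1(C)C | intermediate (not isolated)
18 | (2R)-2-[(2E)-4-hydroxy-3-methylbut-2-en-1-yl]-8'-apo-β-caroten-8'-al | O=C/C(C)=C/C=C/C(C)=C/C=C/C=C(C)/C=C/C=C(C)/C=C/C1=C(C)CC[C@H](C/C=C(\C)CO)C1(C)C | intermediate
19 | 5-{[(2R)-5-methyl-2-(prop-1-en-2-yl)hex-4-en-1-yl]sulfanyl}-1-phenyl-1H-tetrazole | CC(C)=CC[C@@H](CSc1nnnn1-c1ccccc1)C(C)=C | intermediate
20 | 5-{[(2R)-5-methyl-2-(prop-1-en-2-yl)hex-4-en-1-yl]sulfonyl}-1-phenyl-1H-tetrazole | CC(C)=CC[C@@H](CS(=O)(=O)c1nnnn1-c1ccccc1)C(C)=C | intermediate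
21 | (2E)-4-acetoxy-2-methylbut-2-enal | CC(=O)OC/C=C(\C)C=O | starting material
22 | (2E,4E,6S)-3,9-dimethyl-6-(prop-1-en-2-yl)deca-2,4,8-trien-1-yl acetate | CC(C)=CC[C@@H](/C=C/C(C)=C/COC(C)=O)C(C)=C | intermediate
23 | (2E,4E,6S)-6-[1-(acetoxymercurio)-2-hydroxypropan-2-yl]-3,9-dimethyldeca-2,4,8-trien-1-yl acetate (both carbinol epimers) | CC(C)=CC[C@@H](/C=C/C(C)=C/COC(C)=O)C(C)(O)C[Hg]OC(C)=O | intermediate (not isolated)
24 | (2E,4E,6S)-6-(2-hydroxypropan-2-yl)-3,9-dimethyldeca-2,4,8-trien-1-yl acetate | CC(C)=CC[C@@H](/C=C/C(C)=C/COC(C)=O)C(C)(C)O | intermediate (not isolated)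
25 | (2E,4E,6S)-6-(2-hydroxypropan-2-yl)-3,9-dimethyldeca-2,4,8-trien-1-ol | CC(C)=CC[C@@H](/C=C/C(C)=C/CO)C(C)(C)O | intermediate
26 | [(2E,4E,6S)-6-(2-hydroxypropan-2-yl)-3,9-dimethyldeca-2,4,8-trien-1-yl]triphenylphosphonium bromide | CC(C)=CC[C@@H](/C=C/C(C)=C/C[P+](c1ccccc1)(c1ccccc1)c1ccccc1)C(C)(C)O.[Br-] | intermediate
27 | (2R,2'S)-2-[(2E)-4-hydroxy-3-methylbut-2-en-1-yl]-2'-(3-methylbut-2-en-1-yl)-3',4'-didehydro-1',2'-dihydro-β,ψ-caroten-1'-ol | CC(C)=CC[C@@H](/C=C/C(C)=C/C=C/C(C)=C/C=C/C(C)=C/C=C/C=C(C)/C=C/C=C(C)/C=C/C1=C(C)CC[C@H](C/C=C(\C)CO)C1(C)C)C(C)(C)O | target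

**Totals**

Total step count: 17. Longest linear sequence: 12 (steps 1–11, then 17).

**Steps most likely to fail**

1. Step 5. After ionisation the C1 cation may lose a proton (H-2 or a methyl hydrogen) instead of bonding to C6. The resulting open-chain alkene may then re-enter through protonation or add to the chelated ketone, which would lower the yield and erode the configuration at C2. Fallback, from 6 (in place of steps 4 and 5): N-(phenylseleno)phthalimide and SnCl4 in CH2Cl2 at −78 °C → rt should form a bridged seleniranium ion on the isopropenyl group, which the β-keto ester captures at the tertiary carbon C1 without a free cation. This gives the carbocyclic selenide ethyl (3R)-3-[(2E)-4-methoxy-3-methyl-4-oxobut-2-en-1-yl]-2-methyl-6-oxo-2-[(phenylselanyl)methyl]cyclohexane-1-carboxylate F1. Radical deselenation (Bu3SnH, AIBN, PhH, 80 °C) turns CH2SePh into the second C1 methyl and returns to the route at 10.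

2. Step 3. The metathesis may stall because both partners are hindered and the β-keto ester can sequester ruthenium, or a Ru–H species may move the isopropenyl double bond into C1=C2 and destroy the stereocentre. Fallback, from 4: m-CPBA (1 equiv, NaHCO3, CH2Cl2, −20 °C) should epoxidise the more electron-rich trisubstituted alkene to ethyl (6R)-6-[(3,3-dimethyloxiran-2-yl)methyl]-7-methyl-3-oxooct-7-enoate F2. Periodic acid (H5IO6, THF/H2O, 0 °C) cleaves the epoxide to ethyl (6R)-7-methyl-3-oxo-6-(2-oxoethyl)oct-7-enoate F3. Wittig olefination with methyl 2-(triphenyl-λ5-phosphanylidene)propanoate (CH2Cl2, rt, E-selective stabilised ylide) returns to the route at 6.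

3. Step 11. The hindered cyclogeranylidene ylide may add sluggishly, the dial may react at both ends, and Z isomers may persist. Fallback, from 14: Mitsunobu reaction with 2-mercaptobenzothiazole (PPh3, DIAD, THF) gives 2-({[(5R)-5-[(2E)-4-(acetyloxy)-3-methylbut-2-en-1-yl]-2,6,6-trimethylcyclohex-1-en-1-yl]methyl}sulfanyl)-1,3-benzothiazole F4. Molybdate/H2O2 oxidation gives the sulfone 2-({[(5R)-5-[(2E)-4-(acetyloxy)-3-methylbut-2-en-1-yl]-2,6,6-trimethylcyclohex-1-en-1-yl]methyl}sulfonyl)-1,3-benzothiazole F5. Julia–Kocienski olefination of 16 (3 equiv; NaHMDS, THF, −78 °C → rt) gives 17, and K2CO3/MeOH returns to the route at 18.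

**Further compounds**

F1 | step 5 | ethyl (3R)-3-[(2E)-4-methoxy-3-methyl-4-oxobut-2-en-1-yl]-2-methyl-6-oxo-2-[(phenylselanyl)methyl]cyclohexane-1-carboxylate | CCOC(=O)C1C(=O)CC[C@H](C/C=C(\C)C(=O)OC)C1(C)C[Se]c1ccccc1
F2 | step 3 | ethyl (6R)-6-[(3,3-dimethyloxiran-2-yl)methyl]-7-methyl-3-oxooct-7-enoate | CCOC(=O)CC(=O)CC[C@H](CC1OC1(C)C)C(C)=C
F3 | step 3 | ethyl (6R)-7-methyl-3-oxo-6-(2-oxoethyl)oct-7-enoate | CCOC(=O)CC(=O)CC[C@H](CC=O)C(C)=C
F4 | step 11 | 2-({[(5R)-5-[(2E)-4-(acetyloxy)-3-methylbut-2-en-1-yl]-2,6,6-trimethylcyclohex-1-en-1-yl]methyl}sulfanyl)-1,3-benzothiazole | C(C1=C(C)CC[C@H](C/C=C(\C)COC(C)=O)C1(C)C)Sc1nc2ccccc2s1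
F5 | step 11 | 2-({[(5R)-5-[(2E)-4-(acetyloxy)-3-methylbut-2-en-1-yl]-2,6,6-trimethylcyclohex-1-en-1-yl]methyl}sulfonyl)-1,3-benzothiazole | C(C1=C(C)CC[C@H](C/C=C(\C)COC(C)=O)C1(C)C)S(=O)(=O)c1nc2ccccc2s1
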